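# Proposed synthesis of (−)-epigallocatechin 3,4'-di-O-gallate (14)

## Analysis of the target

The target is a flavan-3-ol: a chroman (benzo ring A fused to the oxygen heterocycle, ring C) that carries a 3,4,5-trioxygenated phenyl group (ring B) at C2, with galloyl esters on the ring C oxygen O3 and on the central ring B oxygen O4'. Ring A is a phloroglucinol unit (free hydroxyls at C5 and C7, ether oxygen O1 at C8a). Ring B keeps free hydroxyls at C3' and C5' on either side of the O4' ester. There are two stereocentres, C2 and C3, both R, with the aryl group at C2 and the acyloxy group at C3 cis to each other (the epi series, the less stable arrangement). The sensitive groups are the eight free phenols (oxidised easily under base), the benzylic C2–O1 ether (ionised by acid, or opened through a quinone methide by base once O4' is a phenoxide, and in both cases C2 is scrambled) and the aryl ester at O4', which can shift to O3' or O5' once these are free. The synthesis is hard because the cis relation must be set without C2 ever becoming a cation, O4' must be told apart from O3' and O5' on a symmetric ring, and the phenols must be uncovered at the end without base. The strategy rests on one feature: C4 is an unsubstituted methylene between C3 and C4a, C4a is an ortho carbon of an aryl ether activated by O1, O5 and O7, and O3 can enter as an epoxide oxygen. Ring C can therefore be closed by attack of C4a on the terminal carbon of an oxirane whose other carbon is C3.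

## Retrosynthetic reasoning

**14 from 13.** The ten O–benzyl bonds of the deca-benzyl ether 13 are cut last. A single kind of protecting group on all phenols, on the flavan and on both galloyl units, allows one neutral, base-free deprotection, which is what the oxidisable phenols and the migration-prone O4' ester require. The forward step must remove ten benzyl groups while leaving two esters and the C2–O1 bond intact.

**13 from 10 and 11 (through 12).** The two acyl–oxygen bonds at O3 and O4' are cut. Both acyl groups are the same, so they are introduced together on diol 10, whose only free hydroxyls are O3–H and O4'–H. The acid 11 is activated as its chloride 12. The forward step must acylate a phenol flanked by two benzyloxy groups and a secondary alcohol that sits cis to the C2 aryl group.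

**10 from 9.** The O4'–S bond of the aryl tosylate 9 is cut. O4' has to be marked from the start, and a sulfonate is chosen over an ether for three reasons. It is electron-withdrawing, so it protects C2 against ionisation in every acidic or substitution step before it. It survives the Grignard addition, the Sharpless epoxidation, the Mitsunobu coupling and the Lewis acid of the ring closure. It can be removed reductively without touching benzyl ethers.

**9 from 8 (key disconnection).** The C4–C4a bond is cut, which opens ring C to the aryloxy epoxide 8. This is the one skeletal bond of ring C that can be made without forming or breaking a bond at either stereocentre. Ring A is symmetric, so both ortho carbons lead to the same product, and O3 appears directly as the free hydroxyl needed later. The forward reaction must open the oxirane at its terminal carbon (six-membered ring, not five) and must not ionise the C2–O1 ether.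

**8 from 6 and 7.** The C2–O1 bond is cut. Etherification of the erythro epoxy alcohol 6 with phenol 7 by SN2 displacement at C2 inverts that centre and gives the threo ether, which maps onto the 2,3-cis chroman. The forward step must be a clean inversion at a benzylic carbon next to an oxirane, helped by the electron-poor ring B.

**6 from 5.** The two C–O bonds of the oxirane are cut. A Sharpless kinetic resolution of the racemic allylic alcohol 5 sets C3 by reagent control and fixes C2 by selecting one enantiomer, in one operation. Half of the material is given up at an early, cheap stage.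

**5 from 3 and 4.** The C2–C3 bond is cut to the ring B aldehyde 3 and the vinyl organomagnesium reagent 4, which supplies C3 and C4.

**3 from 2, and 2 from 1.** The two O–benzyl bonds of 3 are cut to the monotosylate 2, and then the O4–S bond of 2 is cut, leading back to the trihydroxybenzaldehyde 1. The forward order (sulfonylation first, then benzylation) uses the higher acidity of O4–H, para to the formyl group, to distinguish it from O3–H and O5–H.

## Alternatives that were turned down

Alternative 1: Ring A itself is disconnected and built by a Danheiser benzannulation. An alkoxycyclobutenone is heated with a siloxyalkyne that already carries C4, C3, C2 and ring B as an acetonide-protected diol chain. Ring opening to a vinylketene, [2+2] addition to the ynol ether, a second ring opening and 6π closure would give 5-(benzyloxy)-2-({(4R,5S)-5-[3,5-bis(benzyloxy)-4-(4-methoxybenzyloxy)phenyl]-2,2-dimethyl-1,3-dioxolan-4-yl}methyl)-3-(triisopropylsilyloxy)phenol A1, a phenol free only at O1.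
- For: the pericyclic cascade fixes the substitution pattern of ring A, and the C4–C4a bond exists before the ring is made, so there is no ring-size question. On this point the route through A1 is stronger than the chosen one. It also gives three differentiated ring A oxygens in A1, useful for analogues.
- Against: ring A of this target is a symmetric, purchasable phloroglucinol unit, so the differentiation is paid for and not used. The siloxyalkyne needs several steps and is hydrolytically fragile. Four classes of protecting group must be handled. After A1, ring C still has to be closed by making O1–C2 at a benzylic carbon para to an alkoxy group, which is the situation most prone to SN1 loss of configuration at C2.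
- Comparison: the sequence through A1 would be roughly twice as long. The chosen strategy gives up the built-in regiochemistry and offers instead a bought ring A, a C2–O1 bond made by SN2 on an electron-poor ring B, and nine steps in all.

Alternative 2: Ring A is disconnected at C4a–C5 and made by a biomimetic, polyketide-type aromatisation on a preformed ring C. An alkylidene β-keto ester on the pyran is treated with a strong alkoxide base. The C4a carbanion attacks the ester carbon C5 with loss of alkoxide, and enolisation would give (2R,3R)-3-(allyloxy)-2-[4-(allyloxy)-3,5-bis(benzyloxy)phenyl]chromane-5,7-diol A2.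
- For: both stereocentres are set on a saturated ring before any electron-rich arene is present, so there is no Friedel–Crafts regiochemistry and no Lewis acid near the benzylic ether. Here the route through A2 is as strong as or stronger than the chosen one. O3 and O4' of A2 share one protecting group and could be freed together.
- Against: the strong base acts on a substrate in which the C3–O bond is allylic to the exocyclic alkene and the C2–H is benzylic and vinylogously acidic. Elimination of the C3 alkoxy group, opening of C2–O1 or epimerisation at C2 would each destroy stereochemistry. Building the cis-disubstituted pyran with its keto ester chain is long. The free 5,7-diol of A2 has to be protected again before the allyl groups can be removed and the two esters made.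
- Comparison: the chosen strategy never exposes the stereocentres to strong base, buys ring A, and needs about half the steps that A2 would cost. In exchange it accepts a ring-size selectivity question in its key step.

Alternative 3: Ring C is disconnected at O1–C8a. A symmetric tris(benzyloxy)arene carrying the C4–C3–C2 chain is oxidised to its radical cation by an acridinium photooxidant under blue light. The C2 hydroxyl attacks the ipso carbon C8a and one benzyloxy group leaves as the alcohol, giving (2R,3R)-5,7-bis(benzyloxy)-2-[3,5-bis(benzyloxy)-4-(tosyloxy)phenyl]-3-(methoxymethoxy)chromane A3.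
- For: on the way to A3 the C–O bond at C2 is never made or broken, so its configuration is secure. This is stronger than the chosen route, where C2–O1 is made by inversion. C4–C4a would come from robust aryl-metal chemistry, and both ortho leaving groups are equivalent.
- Against: alkoxy-for-alkoxy exchange with an alcohol nucleophile is the least developed variant of this photochemistry. The precursor of A3 carries six benzyl aryl ethers, whose radical cations can lose a benzylic proton and be cleaved oxidatively. The radical cation of ring A has a β-oxygenated benzylic C4–C3 bond that can fragment. In A3 the oxygen O3 is masked as an acetal, which has to be removed with acid next to the benzylic ether before the tosylate can be cleaved and the esters made; masking and unmasking cost two steps.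
- Comparison: the chosen strategy reaches alcohol 9 directly, two steps shorter than the path through A3, and its key step is thermal chemistry with close precedent. It compensates for the weaker guarantee at C2 by making ring B electron-poor, so that both the etherification and the cyclisation proceed without a C2 cation.

Key step: step 6

Remark on the chemistry (assumption): compounds 1, 4, 7 and 11 are taken as purchased; 1 is sold as a hydrate and is dried azeotropically with toluene before step 1.

## Route

Step 1
Reactants: 1 3,4,5-trihydroxybenzaldehyde
Product: 2 4-formyl-2,6-dihydroxyphenyl 4-methylbenzenesulfonate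
Conditions: TsCl (1.0 equiv), K2CO3 (1.0 equiv), acetone, Ar, 0 °C → rt
Reagents that add atoms: p-toluenesulfonyl chloride, Cc1ccc(S(=O)(=O)Cl)cc1
Why: Phenol sulfonylation; with one equivalent of weak base only the most acidic hydroxyl (O4–H, para to the formyl group) is ionised, the same bias that makes para-O-alkylation of gallates selective, so the tosyl group should go to O4.

Step 2
Reactants: 2 4-formyl-2,6-dihydroxyphenyl 4-methylbenzenesulfonate
Product: 3 2,6-bis(benzyloxy)-4-formylphenyl 4-methylbenzenesulfonate
Conditions: BnBr (2.4 equiv), K2CO3, DMF, rt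
Reagents that add atoms: benzyl bromide, BrCc1ccccc1
Why: Williamson etherification of the two remaining, equivalent phenols; the aryl sulfonate is inert to carbonate at room temperature, and a sulfonyl shift to a neighbouring phenoxide is disfavoured because in-line displacement at sulfur cannot be reached in a five-membered transition state.

Step 3
Reactants: 3 2,6-bis(benzyloxy)-4-formylphenyl 4-methylbenzenesulfonate; 4 vinylmagnesium bromide
Product: 5 racemic 2,6-bis(benzyloxy)-4-(1-hydroxyprop-2-en-1-yl)phenyl 4-methylbenzenesulfonate
Conditions: THF, −78 °C; aq. NH4Cl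
Reagents that add atoms: none
Why: Grignard 1,2-addition to an aromatic aldehyde; at −78 °C the aldehyde should be consumed far faster than the aryl sulfonate is attacked at sulfur, and the carbinol centre is made racemic on purpose, to be resolved in step 4.

Step 4
Reactants: 5 racemic 2,6-bis(benzyloxy)-4-(1-hydroxyprop-2-en-1-yl)phenyl 4-methylbenzenesulfonate
Product: 6 2,6-bis(benzyloxy)-4-{(S)-hydroxy[(2R)-oxiran-2-yl]methyl}phenyl 4-methylbenzenesulfonate (erythro)
Conditions: Ti(OiPr)4 (0.15 equiv), L-(+)-diisopropyl tartrate (0.20 equiv), t-BuOOH (0.45 equiv), 4 Å MS, CH2Cl2, −20 °C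
Reagents that add atoms: tert-butyl hydroperoxide, CC(C)(C)OO
Why: Sharpless kinetic resolution of a secondary allylic alcohol: with the L-(+)-tartrate the (R)-enantiomer of 5 should be epoxidised much faster than the (S)-enantiomer and on the face that gives the erythro epoxy alcohol, while the (S)-enantiomer stays behind. The oxirane carbon is thus set R by the reagent and the carbinol (S by descriptor in 6, because the oxirane carbon now outranks the aryl group) by selection. Stopping below half conversion keeps the enantiomeric purity of 6 high, and the catalytic, sieve-dried protocol limits opening of the terminal epoxide by isopropoxide.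

Step 5
Reactants: 6 2,6-bis(benzyloxy)-4-{(S)-hydroxy[(2R)-oxiran-2-yl]methyl}phenyl 4-methylbenzenesulfonate; 7 3,5-bis(benzyloxy)phenol
Product: 8 2,6-bis(benzyloxy)-4-{(R)-[3,5-bis(benzyloxy)phenoxy][(2R)-oxiran-2-yl]methyl}phenyl 4-methylbenzenesulfonate (threo)
Conditions: PPh3, DIAD, toluene, 0 °C → rt
Reagents that add atoms: none
Why: Mitsunobu etherification: the alkoxyphosphonium ion of 6 is displaced by the phenoxide of 7 in an SN2 step, so the benzylic carbon is inverted from S to R (erythro to threo) while the oxirane carbon is untouched. The tosyloxy and meta-benzyloxy groups of ring B make a benzylic cation unfavourable, which should keep the displacement stereospecific.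

Step 6
Reactants: 8 2,6-bis(benzyloxy)-4-{(R)-[3,5-bis(benzyloxy)phenoxy][(2R)-oxiran-2-yl]methyl}phenyl 4-methylbenzenesulfonate
Product: 9 (2R,3R)-5,7-bis(benzyloxy)-2-[3,5-bis(benzyloxy)-4-(tosyloxy)phenyl]chroman-3-ol
Conditions: Sc(OTf)3 (10 mol %), (CF3)2CHOH/CH2Cl2, 0.01 M, 0 °C → rt
Reagents that add atoms: none
Why: Sc(OTf)3, helped by the strongly hydrogen-bond-donating, non-nucleophilic solvent, binds the oxirane oxygen, and the ring A carbon ortho to O1 (C4a, also ortho to one benzyloxy group and para to the other) attacks the terminal oxirane carbon C4 in an SN2-like Friedel–Crafts alkylation; loss of the proton from the arenium ion restores ring A and O3 is released as the free hydroxyl. The closest known reaction type is the Lewis acid- or fluoroalcohol-promoted intramolecular epoxy–arene cyclisation of aryl glycidyl ethers to chroman-3-ols. Ring C closes in the 6-endo mode with respect to the epoxide, the new bond being C4–C4a. No stereocentre is created: neither C2–O1 nor C3–O3 is broken, so the threo relation of 8 is carried over as the 2,3-cis relation of 9. The step needs attack at C4 (6-endo) and not at C3 (5-exo), which is secured because C4 is primary and unhindered while C3 is secondary and flanked by the inductively deactivating C2. It also needs C2 to stay intact, which is secured by the tosyloxy group and the two meta benzyloxy groups of ring B, which make a cation at C2 unfavourable. Site selectivity on ring A is not an issue, because the two ortho carbons are equivalent and the para carbon cannot reach the epoxide; high dilution should suppress intermolecular alkylation there.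

Step 7
Reactants: 9 (2R,3R)-5,7-bis(benzyloxy)-2-[3,5-bis(benzyloxy)-4-(tosyloxy)phenyl]chroman-3-ol
Product: 10 (2R,3R)-5,7-bis(benzyloxy)-2-[3,5-bis(benzyloxy)-4-hydroxyphenyl]chroman-3-ol
Conditions: Mg turnings (10 equiv), MeOH/THF, rt, sonication; aq. NH4Cl
Reagents that add atoms: none
Why: Dissolving-metal reductive cleavage of an aryl sulfonate (electron transfer to the arenesulfonyl group, S–O scission), a known chemoselective detosylation that should leave benzyl ethers, the secondary alcohol and the chroman untouched; room temperature keeps the 4'-phenoxide from opening ring C.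

Step 8
Reactants: 10 (2R,3R)-5,7-bis(benzyloxy)-2-[3,5-bis(benzyloxy)-4-hydroxyphenyl]chroman-3-ol; 11 3,4,5-tris(benzyloxy)benzoic acid
Product: 13 (2R,3R)-5,7-bis(benzyloxy)-2-{3,5-bis(benzyloxy)-4-[3,4,5-tris(benzyloxy)benzoyloxy]phenyl}chroman-3-yl 3,4,5-tris(benzyloxy)benzoate, via 3,4,5-tris(benzyloxy)benzoyl chloride 12 (not isolated)
Conditions: 11 (3 equiv), (COCl)2, DMF (cat.), CH2Cl2, 0 °C → rt, evaporate; then 10, Et3N, DMAP, CH2Cl2, 0 °C → rt
Reagents that add atoms: none
Why: Acid chloride formation followed by DMAP-catalysed acylation (nucleophilic catalysis); the acylpyridinium ion is reactive enough to esterify both the di-ortho-substituted 4'-phenol and the hindered 3-hydroxyl, which are the only free hydroxyls of 10.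

Step 9
Reactants: 13 (2R,3R)-5,7-bis(benzyloxy)-2-{3,5-bis(benzyloxy)-4-[3,4,5-tris(benzyloxy)benzoyloxy]phenyl}chroman-3-yl 3,4,5-tris(benzyloxy)benzoate
Product: 14 (−)-epigallocatechin 3,4'-di-O-gallate, (2R,3R)-2-{3,5-dihydroxy-4-[(3,4,5-trihydroxybenzoyl)oxy]phenyl}-5,7-dihydroxychroman-3-yl 3,4,5-trihydroxybenzoate
Conditions: H2 (1 atm), Pd(OH)2 on carbon, THF/MeOH, rt; filter, evaporate below 30 °C
Reagents that add atoms: none
Why: Catalytic hydrogenolysis of ten aryl benzyl ethers; under neutral conditions at room temperature the two esters and the C2–O1 bond should survive, neither stereocentre is touched, and the absence of base should hold the O4' ester in place.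

## Compound list

1 | 3,4,5-trihydroxybenzaldehyde | O=Cc1cc(O)c(O)c(O)c1 | starting material
2 | 4-formyl-2,6-dihydroxyphenyl 4-methylbenzenesulfonate | Cc1ccc(S(=O)(=O)Oc2c(O)cc(C=O)cc2O)cc1 | intermediate
3 | 2,6-bis(benzyloxy)-4-formylphenyl 4-methylbenzenesulfonate | Cc1ccc(S(=O)(=O)Oc2c(OCc3ccccc3)cc(C=O)cc2OCc2ccccc2)cc1 | intermediate
4 | vinylmagnesium bromide | C=C[Mg]Br | starting material
5 | racemic 2,6-bis(benzyloxy)-4-(1-hydroxyprop-2-en-1-yl)phenyl 4-methylbenzenesulfonate | Cc1ccc(S(=O)(=O)Oc2c(OCc3ccccc3)cc(C(O)C=C)cc2OCc2ccccc2)cc1 | intermediate
6 | 2,6-bis(benzyloxy)-4-{(S)-hydroxy[(2R)-oxiran-2-yl]methyl}phenyl 4-methylbenzenesulfonate | Cc1ccc(S(=O)(=O)Oc2c(OCc3ccccc3)cc([C@H](O)[C@H]3CO3)cc2OCc2ccccc2)cc1 | intermediate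
7 | 3,5-bis(benzyloxy)phenol | Oc1cc(OCc2ccccc2)cc(OCc2ccccc2)c1 | starting material
8 | 2,6-bis(benzyloxy)-4-{(R)-[3,5-bis(benzyloxy)phenoxy][(2R)-oxiran-2-yl]methyl}phenyl 4-methylbenzenesulfonate | Cc1ccc(S(=O)(=O)Oc2c(OCc3ccccc3)cc([C@@H](Oc3cc(OCc4ccccc4)cc(OCc4ccccc4)c3)[C@H]3CO3)cc2OCc2ccccc2)cc1 | intermediate
9 | (2R,3R)-5,7-bis(benzyloxy)-2-[3,5-bis(benzyloxy)-4-(tosyloxy)phenyl]chroman-3-ol | Cc1ccc(S(=O)(=O)Oc2c(OCc3ccccc3)cc([C@H]3Oc4cc(OCc5ccccc5)cc(OCc5ccccc5)c4C[C@H]3O)cc2OCc2ccccc2)cc1 | intermediate
10 | (2R,3R)-5,7-bis(benzyloxy)-2-[3,5-bis(benzyloxy)-4-hydroxyphenyl]chroman-3-ol | Oc1c(OCc2ccccc2)cc([C@H]2Oc3cc(OCc4ccccc4)cc(OCc4ccccc4)c3C[C@H]2O)cc1OCc1ccccc1 | intermediate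
11 | 3,4,5-tris(benzyloxy)benzoic acid | O=C(O)c1cc(OCc2ccccc2)c(OCc2ccccc2)c(OCc2ccccc2)c1 | starting material
12 | 3,4,5-tris(benzyloxy)benzoyl chloride | O=C(Cl)c1cc(OCc2ccccc2)c(OCc2ccccc2)c(OCc2ccccc2)c1 | intermediate
13 | (2R,3R)-5,7-bis(benzyloxy)-2-{3,5-bis(benzyloxy)-4-[3,4,5-tris(benzyloxy)benzoyloxy]phenyl}chroman-3-yl 3,4,5-tris(benzyloxy)benzoate | O=C(Oc1c(OCc2ccccc2)cc([C@H]2Oc3cc(OCc4ccccc4)cc(OCc4ccccc4)c3C[C@H]2OC(=O)c2cc(OCc3ccccc3)c(OCc3ccccc3)c(OCc3ccccc3)c2)cc1OCc1ccccc1)c1cc(OCc2ccccc2)c(OCc2ccccc2)c(OCc2ccccc2)c1 | intermediate
14 | (−)-epigallocatechin 3,4'-di-O-gallate | O=C(Oc1c(O)cc([C@H]2Oc3cc(O)cc(O)c3C[C@H]2OC(=O)c2cc(O)c(O)c(O)c2)cc1O)c1cc(O)c(O)c(O)c1 | target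

## Step count and least certain steps

Total step count: 9. Longest linear sequence: 9 steps (1 to 14); 4, 7 and 11 join it as purchased components.

**Step 6 (key step).** Three processes could compete with the ring closure:
- ionisation of the benzylic C2–O1 ether under the Lewis acid, leading to ether cleavage or loss of configuration at C2;
- a 1,2-shift of hydride or aryl onto C3 of the activated oxirane (Meinwald or semipinacol type);
- opening at C3 to the five-membered ring, if the terminal carbon is less favoured than expected.

The fallback reverses the polarity of the closure; it sets out from 6 and 7 and returns at 9. Phenol 7 is iodinated next to the hydroxyl (N-iodosuccinimide, CH2Cl2, 0 °C; the isomer iodinated between the two benzyloxy groups is removed by chromatography) to 3,5-bis(benzyloxy)-2-iodophenol F1. Mitsunobu coupling of 6 with F1 under the conditions of step 5 gives 2,6-bis(benzyloxy)-4-{(R)-[3,5-bis(benzyloxy)-2-iodophenoxy][(2R)-oxiran-2-yl]methyl}phenyl 4-methylbenzenesulfonate F2. LiBr and AcOH in THF open the oxirane at its terminal carbon to 2,6-bis(benzyloxy)-4-{(1R,2S)-1-[3,5-bis(benzyloxy)-2-iodophenoxy]-3-bromo-2-hydroxypropyl}phenyl 4-methylbenzenesulfonate F3. Et3SiCl and imidazole give 2,6-bis(benzyloxy)-4-{(1R,2S)-1-[3,5-bis(benzyloxy)-2-iodophenoxy]-3-bromo-2-(triethylsilyloxy)propyl}phenyl 4-methylbenzenesulfonate F4. Iodine–lithium exchange (n-BuLi, one equivalent, THF, −78 °C) makes the aryllithium at C4a, which displaces the primary bromide in a 6-exo-tet alkylation to give (2R,3R)-5,7-bis(benzyloxy)-2-[3,5-bis(benzyloxy)-4-(tosyloxy)phenyl]-3-(triethylsilyloxy)chroman F5. HF·pyridine in THF at 0 °C removes the silyl group without endangering the aryl sulfonate, and the sequence rejoins the route at 9. No Lewis acid is used and the ring size is fixed by the position of the bromide.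

**Step 5.** The displacement takes place at a hindered carbinol that is deactivated inductively by the neighbouring oxirane. It may be slow, so that alkylation of the reduced azodicarboxylate or opening of the epoxide by phenoxide competes, and any SN1 component would erode the inversion. The fallback sets out from 6 and returns at 8: MsCl and Et3N at −20 °C give (S)-[3,5-bis(benzyloxy)-4-(tosyloxy)phenyl][(2R)-oxiran-2-yl]methyl methanesulfonate F6, an isolated electrophile, which is displaced with inversion by the cesium salt of 7 (Cs2CO3, DMF, rt) to give 8.

**Step 4.** A terminal vinyl carbinol gives only a moderate rate difference between the enantiomers, so the enantiomeric purity of the epoxy alcohol falls as conversion nears one half. Tetravalent titanium can also open the terminal epoxide. The fallback separates resolution from epoxidation; it sets out from 5 and returns at 6. Immobilised Candida antarctica lipase B with vinyl acetate in toluene should acetylate the (R)-enantiomer (Kazlauskas rule, aryl as the large group) to (R)-1-[3,5-bis(benzyloxy)-4-(tosyloxy)phenyl]prop-2-en-1-yl acetate F7, which is separated from the unreacted (S)-alcohol. K2CO3 in MeOH gives 2,6-bis(benzyloxy)-4-[(1R)-1-hydroxyprop-2-en-1-yl]phenyl 4-methylbenzenesulfonate F8. This single enantiomer is epoxidised to completion with Ti(OiPr)4, L-(+)-diisopropyl tartrate and a full equivalent of t-BuOOH (matched case) to give 6.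

**Step 1.** Site selectivity may be incomplete (sulfonylation at O3, or twice), and the pyrogallol can be oxidised by air under base. The fallback fixes the regiochemistry by the well-established para-selective O-alkylation and installs the tosyl group on a single free phenol; it sets out from 1 and returns at 3. Allyl bromide (1 equiv) and KHCO3 in DMF give 4-(allyloxy)-3,5-dihydroxybenzaldehyde F9. BnBr and K2CO3 give 4-(allyloxy)-3,5-bis(benzyloxy)benzaldehyde F10. Pd(PPh3)4 and K2CO3 in MeOH remove the allyl group to give 3,5-bis(benzyloxy)-4-hydroxybenzaldehyde F11. TsCl, Et3N and DMAP in CH2Cl2 then give 3.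

**Step 9.** Once O3' and O5' are free, the O4' galloyl group can migrate to them or be lost by methanolysis. Removal of ten benzyl groups may stall, and prolonged exposure may hydrogenolyse the C2–O1 bond. The fallback sets out from 13 and returns at 14: non-reductive debenzylation with BCl3 and pentamethylbenzene in CH2Cl2 at −78 °C, followed by an acidic quench. The medium stays acidic throughout, which disfavours acyl shift, and no hydrogen is present. No new compound is made on this path (entry F0).

## Further compounds

F1 | step 6 | 3,5-bis(benzyloxy)-2-iodophenol | Oc1cc(OCc2ccccc2)cc(OCc2ccccc2)c1I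
F2 | step 6 | 2,6-bis(benzyloxy)-4-{(R)-[3,5-bis(benzyloxy)-2-iodophenoxy][(2R)-oxiran-2-yl]methyl}phenyl 4-methylbenzenesulfonate | Cc1ccc(S(=O)(=O)Oc2c(OCc3ccccc3)cc([C@@H](Oc3cc(OCc4ccccc4)cc(OCc4ccccc4)c3I)[C@H]3CO3)cc2OCc2ccccc2)cc1
F3 | step 6 | 2,6-bis(benzyloxy)-4-{(1R,2S)-1-[3,5-bis(benzyloxy)-2-iodophenoxy]-3-bromo-2-hydroxypropyl}phenyl 4-methylbenzenesulfonate | Cc1ccc(S(=O)(=O)Oc2c(OCc3ccccc3)cc([C@@H](Oc3cc(OCc4ccccc4)cc(OCc4ccccc4)c3I)[C@H](O)CBr)cc2OCc2ccccc2)cc1
F4 | step 6 | 2,6-bis(benzyloxy)-4-{(1R,2S)-1-[3,5-bis(benzyloxy)-2-iodophenoxy]-3-bromo-2-(triethylsilyloxy)propyl}phenyl 4-methylbenzenesulfonate | Cc1ccc(S(=O)(=O)Oc2c(OCc3ccccc3)cc([C@@H](Oc3cc(OCc4ccccc4)cc(OCc4ccccc4)c3I)[C@H](O[Si](CC)(CC)CC)CBr)cc2OCc2ccccc2)cc1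
F5 | step 6 | (2R,3R)-5,7-bis(benzyloxy)-2-[3,5-bis(benzyloxy)-4-(tosyloxy)phenyl]-3-(triethylsilyloxy)chroman | Cc1ccc(S(=O)(=O)Oc2c(OCc3ccccc3)cc([C@H]3Oc4cc(OCc5ccccc5)cc(OCc5ccccc5)c4C[C@H]3O[Si](CC)(CC)CC)cc2OCc2ccccc2)cc1
F6 | step 5 | (S)-[3,5-bis(benzyloxy)-4-(tosyloxy)phenyl][(2R)-oxiran-2-yl]methyl methanesulfonate | Cc1ccc(S(=O)(=O)Oc2c(OCc3ccccc3)cc([C@H](OS(C)(=O)=O)[C@H]3CO3)cc2OCc2ccccc2)cc1
F7 | step 4 | (R)-1-[3,5-bis(benzyloxy)-4-(tosyloxy)phenyl]prop-2-en-1-yl acetate | Cc1ccc(S(=O)(=O)Oc2c(OCc3ccccc3)cc([C@H](OC(C)=O)C=C)cc2OCc2ccccc2)cc1
F8 | step 4 | 2,6-bis(benzyloxy)-4-[(1R)-1-hydroxyprop-2-en-1-yl]phenyl 4-methylbenzenesulfonate | Cc1ccc(S(=O)(=O)Oc2c(OCc3ccccc3)cc([C@H](O)C=C)cc2OCc2ccccc2)cc1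
F9 | step 1 | 4-(allyloxy)-3,5-dihydroxybenzaldehyde | C=CCOc1c(O)cc(C=O)cc1O
F10 | step 1 | 4-(allyloxy)-3,5-bis(benzyloxy)benzaldehyde | C=CCOc1c(OCc2ccccc2)cc(C=O)cc1OCc1ccccc1
F11 | step 1 | 3,5-bis(benzyloxy)-4-hydroxybenzaldehyde | O=Cc1cc(OCc2ccccc2)c(O)c(OCc2ccccc2)c1
F0 | step 9 | none | none
A1 | alternative 1 | 5-(benzyloxy)-2-({(4R,5S)-5-[3,5-bis(benzyloxy)-4-(4-methoxybenzyloxy)phenyl]-2,2-dimethyl-1,3-dioxolan-4-yl}methyl)-3-(triisopropylsilyloxy)phenol | COc1ccc(COc2c(OCc3ccccc3)cc([C@@H]3OC(C)(C)O[C@@H]3Cc3c(O)cc(OCc4ccccc4)cc3O[Si](C(C)C)(C(C)C)C(C)C)cc2OCc2ccccc2)cc1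
A2 | alternative 2 | (2R,3R)-3-(allyloxy)-2-[4-(allyloxy)-3,5-bis(benzyloxy)phenyl]chromane-5,7-diol | C=CCOc1c(OCc2ccccc2)cc([C@H]2Oc3cc(O)cc(O)c3C[C@H]2OCC=C)cc1OCc1ccccc1
A3 | alternative 3 | (2R,3R)-5,7-bis(benzyloxy)-2-[3,5-bis(benzyloxy)-4-(tosyloxy)phenyl]-3-(methoxymethoxy)chromane | Cc1ccc(S(=O)(=O)Oc2c(OCc3ccccc3)cc([C@H]3Oc4cc(OCc5ccccc5)cc(OCc5ccccc5)c4C[C@H]3OCOC)cc2OCc2ccccc2)cc1
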